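## Retrosynthetic overview
1. 25 ⇒ 22: the C15 ester side chain goes on last (acylation with 13, then Br → OH).
2. 22 ⇒ 18 (key step): one chromium-catalysed asymmetric allylation makes C7–C8 and closes the ten-membered carbocycle (ring A). The new C8 oxygen then attacks C12, closes the trans γ-lactone (ring B), opens a sacrificial eight-membered lactone (ring C) and frees C15–OH.
3. 18 ⇒ 16: ring C comes from ring-closing metathesis (C7=C11). The small ring locks the olefin geometry that the chair transition state turns into the trans ring fusion.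
4. 16 ⇒ 7 + 11: an E-selective Wittig reaction sets C1=C10 (CH2OAc trans to C2); 11 brings C8, C9, C10 and C14.
5. 7 ⇒ 1 + 2 + 3: three-component anti-carbomagnesiation of propargyl alcohol sets C4=C5. Ring order: C first, then A and B together (C is lost).

Locants are germacrane locants: C7/C8 = ring fusion, C11–C13 = lactone acrylate carbons, C14 = CH2OAc carbon on C10, C15 = CH2O carbon on C4.

The enantiomer of the ligand that steers the allyl group to the Re face of the aldehyde is used in step 9.

## Route

Step 1
Reactants: 1 2-(2-bromoethyl)-1,3-dioxane; 2 prop-2-yn-1-ol; 3 allyl bromide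
Product: 6 (2Z)-2-[2-(1,3-dioxan-2-yl)ethyl]hexa-2,5-dien-1-ol, via Grignard reagent 4 (not isolated), via vinylmagnesium chelate 5 (not isolated)
Conditions: Mg, THF, 25–35 °C; 2 (0.4 equiv), CuI (10 mol %), THF, 0 °C to rt; 3 (excess), 0 °C to rt; aq NH4Cl
Reagents that add atoms: none
Why: Copper-catalysed anti-carbomagnesiation of the propargylic alkoxide (Duboudin–Jousseaume reaction) puts the alkyl group on the inner alkyne carbon and magnesium cis to CH2O in a five-membered chelate, so allylation with retention fixes C4=C5 with C15 cis to C6.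

Step 2
Reactants: 6 (2Z)-2-[2-(1,3-dioxan-2-yl)ethyl]hexa-2,5-dien-1-ol
Product: 7 (4Z)-4-(hydroxymethyl)octa-4,7-dienal (in equilibrium with its six-membered lactol)
Conditions: 2 M HCl, THF, rt
Reagents that add atoms: water, O
Why: This is acid-catalysed acetal hydrolysis; the primary allylic alcohol and the skipped diene tolerate dilute acid at room temperature, and the aldehyde is protected as its lactol.

Step 3
Reactants: 8 [2-(1,3-dioxolan-2-yl)ethyl]triphenylphosphonium bromide; 9 ethyl formate
Product: 11 3-(1,3-dioxolan-2-yl)-2-(triphenylphosphoranylidene)propanal, via phosphorus ylide 10 (not isolated)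
Conditions: KOtBu, THF, 0 °C; HCO2Et, 0 °C to rt
Reagents that add atoms: none
Why: This is C-formylation of a non-stabilised ylide by a formate ester (ylide acylation); the released ethoxide deprotonates the acylphosphonium ion to the stabilised formyl ylide.

Step 4
Reactants: 7 (4Z)-4-(hydroxymethyl)octa-4,7-dienal; 11 3-(1,3-dioxolan-2-yl)-2-(triphenylphosphoranylidene)propanal
Product: 12 (2E,6Z)-2-(1,3-dioxolan-2-ylmethyl)-6-(hydroxymethyl)deca-2,6,9-trienal
Conditions: toluene, 90 °C
Reagents that add atoms: none
Why: Wittig olefination with an α-substituted stabilised ylide gives the E-enal (CHO trans to C2, C9 cis to C2), which is the C1=C10 geometry of the target; the lactol reacts through its open form.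

Step 5
Reactants: 12 (2E,6Z)-2-(1,3-dioxolan-2-ylmethyl)-6-(hydroxymethyl)deca-2,6,9-trienal; 13 2-(bromomethyl)acrylic acid
Product: 14 C15 2-(bromomethyl)acrylate ester of enal 12
Conditions: DCC, DMAP (5 mol %), CH2Cl2, −20 to 0 °C
Reagents that add atoms: none
Why: Steglich esterification of the only free hydroxyl; low temperature and little DMAP keep the activated allylic bromide intact, and the enal and acetal do not react.

Step 6
Reactants: 14 C15 2-(bromomethyl)acrylate ester of enal 12
Product: 16 C14 acetate with C15 2-(bromomethyl)acrylate and C8 dioxolane (acyclic triene), via allylic alcohol 15 (not isolated)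
Conditions: NaBH4, CeCl3·7H2O, MeOH, −78 °C; extractive work-up; AcCl, 2,4,6-collidine, CH2Cl2, −78 to 0 °C
Reagents that add atoms: acetyl chloride, CC(=O)Cl
Why: Luche 1,2-reduction of the enal at −78 °C is far faster than hydride attack on the bromomethylacrylate, and the hindered base collidine allows acetylation of the new primary alcohol without quaternisation at the allylic bromide.

Step 7
Reactants: 16 C14 acetate with C15 2-(bromomethyl)acrylate and C8 dioxolane
Product: 17 (3E,6Z)-3-(bromomethyl)-7-[(3E)-4-(acetoxymethyl)-5-(1,3-dioxolan-2-yl)pent-3-enyl]-5,8-dihydro-2H-oxocin-2-one (ring C)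
Conditions: second-generation Hoveyda–Grubbs catalyst (H2IMes)Cl2Ru=CH(C6H4-2-OiPr) (10 mol %), 1,4-benzoquinone (20 mol %), toluene (2 mM), 80 °C
Reagents that add atoms: none
Why: Ring-closing metathesis joins the only terminal olefin to the tethered acrylate, helped by the cis C4=C5 bond in the chain; in an eight-membered ring the new C7=C11 bond can only be cis (C6 cis to C12, CH2Br trans to C6).

Step 8
Reactants: 17 eight-membered lactone acetal
Product: 18 eight-membered lactone aldehyde (C8 = CHO)
Conditions: 50 % aq TFA, CH2Cl2, 0 °C, short contact; NaHCO3 quench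
Reagents that add atoms: water, O
Why: Acetal hydrolysis at low temperature and short contact time keeps the β,γ-unsaturated aldehyde out of conjugation; the lactone, acetate and allylic bromide survive.

Step 9
Reactants: 18 eight-membered lactone aldehyde
Product: 22 (7R,8S)-14-acetoxy-15-hydroxygermacra-1(10),4,11(13)-trien-12,8-olide (1(10) ring-cis and 4 ring-trans), via allylchromium species 19 (not isolated), via silyl ether 20 (not isolated), via hydroxy lactone 21 (not isolated)
Conditions: CrCl2 (30 mol %), C2-symmetric 1,8-bis(4-isopropyl-4,5-dihydrooxazol-2-yl)-3,6-diphenyl-9H-carbazole (33 mol %, the antipode that furnishes 22), iPr2NEt (60 mol %), Mn (3 equiv), Me3SiCl (2 equiv), THF, syringe-pump addition of 18 to 5 mM, 0 °C to rt; then 1 M HCl, THF, rt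
Reagents that add atoms: none
Why: Proposed new method: divalent chromium turns the allylic bromide into an allylchromium species whose C7=C11 bond cannot isomerise inside ring C (C6 stays trans to the CH2Cr carbon, the E-crotyl situation), so the closed chair transition state with C6 and C9 equatorial gives the anti adduct, the chiral chromium complex selects the Re face of the aldehyde (8S, hence 7R), and after desilylation the C8 hydroxyl attacks the strained lactone carbonyl to give the trans γ-lactone and free C15–OH; the closest known reaction types are the catalytic asymmetric Nozaki–Hiyama–Kishi 2-(alkoxycarbonyl)allylation–lactonisation of aldehydes and the chromium-mediated allyl bromide–aldehyde closure of germacrane ten-membered rings.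

Step 10
Reactants: 22 (7R,8S)-14-acetoxy-15-hydroxygermacra-1(10),4,11(13)-trien-12,8-olide; 13 2-(bromomethyl)acrylic acid
Product: 23 C15 2-(bromomethyl)acrylate ester of 22
Conditions: DCC, DMAP (5 mol %), CH2Cl2, −20 to 0 °C
Reagents that add atoms: none
Why: Steglich esterification of the single free primary allylic alcohol; the α-methylene lactone, the acetate and both stereocentres are untouched.

Step 11
Reactants: 23 C15 2-(bromomethyl)acrylate ester of 22
Product: 25 target CNP0126545.1, via allylammonium bromide 24 (not isolated)
Conditions: DABCO (1 equiv), THF, 0 °C; H2O, NaHCO3, rt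
Reagents that add atoms: water, O
Why: DABCO displaces bromide to give the allylammonium salt and water replaces the amine (double allylic substitution on a degenerate 2-carboxyallyl unit), which gives the 2-(hydroxymethyl)acrylate under conditions too mild to touch the acetate, the lactone or C7/C8.

## Compound list
1 | 2-(2-bromoethyl)-1,3-dioxane | BrCCC1OCCCO1 | starting material
2 | prop-2-yn-1-ol | C#CCO | starting material
3 | allyl bromide | C=CCBr | starting material
4 | 2-(1,3-dioxan-2-yl)ethylmagnesium bromide | Br[Mg]CCC1OCCCO1 | intermediate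
5 | vinylmagnesium chelate (Mg bound to the alkoxide O and the vinylic CH) | O1CC(CCC2OCCCO2)=C[Mg]1 | intermediate
6 | (2Z)-2-[2-(1,3-dioxan-2-yl)ethyl]hexa-2,5-dien-1-ol | OC/C(CCC1OCCCO1)=C\CC=C | intermediate
7 | (4Z)-4-(hydroxymethyl)octa-4,7-dienal | OC/C(CCC=O)=C\CC=C | intermediate
8 | [2-(1,3-dioxolan-2-yl)ethyl]triphenylphosphonium bromide | [Br-].C1COC(CC[P+](c2ccccc2)(c2ccccc2)c2ccccc2)O1 | starting material
9 | ethyl formate | CCOC=O | starting material
10 | [2-(1,3-dioxolan-2-yl)ethylidene]triphenylphosphorane | C1COC(CC=P(c2ccccc2)(c2ccccc2)c2ccccc2)O1 | intermediate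
11 | 3-(1,3-dioxolan-2-yl)-2-(triphenylphosphoranylidene)propanal | O=CC(CC1OCCO1)=P(c1ccccc1)(c1ccccc1)c1ccccc1 | intermediate
12 | (2E,6Z)-2-(1,3-dioxolan-2-ylmethyl)-6-(hydroxymethyl)deca-2,6,9-trienal | O=C/C(CC1OCCO1)=C/CC/C(CO)=C/CC=C | intermediate
13 | 2-(bromomethyl)acrylic acid | C=C(CBr)C(=O)O | starting material
14 | C15 2-(bromomethyl)acrylate ester of 12 | O=C/C(CC1OCCO1)=C/CC/C(COC(=O)C(=C)CBr)=C/CC=C | intermediate
15 | C14 allylic alcohol from 14 | OC/C(CC1OCCO1)=C/CC/C(COC(=O)C(=C)CBr)=C/CC=C | intermediate
16 | C14 acetate of 15 | CC(=O)OC/C(CC1OCCO1)=C/CC/C(COC(=O)C(=C)CBr)=C/CC=C | intermediate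
17 | eight-membered lactone (ring C), C8 dioxolane | O=C1OC/C(CC/C=C(/COC(C)=O)CC2OCCO2)=C\C/C=C1/CBr | intermediate
18 | eight-membered lactone, C8 aldehyde | O=C1OC/C(CC/C=C(/COC(C)=O)CC=O)=C\C/C=C1/CBr | intermediate
19 | allylchromium species (trivalent chromium, chiral ligand omitted) | O=C1OC/C(CC/C=C(/COC(C)=O)CC=O)=C\C/C=C1/C[Cr](Cl)Cl | intermediate
20 | C8 trimethylsilyl ether of the ring A/ring C bicycle | O=C1OC/C2=C\C[C@H](C1=C)[C@@H](O[Si](C)(C)C)C/C(COC(C)=O)=C\CC2 | intermediate
21 | C8 alcohol of the ring A/ring C bicycle | O=C1OC/C2=C\C[C@H](C1=C)[C@@H](O)C/C(COC(C)=O)=C\CC2 | intermediate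
22 | (7R,8S)-14-acetoxy-15-hydroxygermacra-1(10),4,11(13)-trien-12,8-olide | OC/C1=C\C[C@@H]2C(=C)C(=O)O[C@H]2C/C(COC(C)=O)=C\CC1 | intermediate
23 | C15 2-(bromomethyl)acrylate of 22 | C=C(CBr)C(=O)OC/C1=C\C[C@@H]2C(=C)C(=O)O[C@H]2C/C(COC(C)=O)=C\CC1 | intermediate
24 | DABCO allylammonium bromide from 23 | [Br-].C=C(C[N+]34CCN(CC3)CC4)C(=O)OC/C1=C\C[C@@H]2C(=C)C(=O)O[C@H]2C/C(COC(C)=O)=C\CC1 | intermediate
25 | CNP0126545.1 | C=C(CO)C(=O)OC/C1=C\C[C@@H]2C(=C)C(=O)O[C@H]2C/C(COC(C)=O)=C\CC1 | target

## Step count and risks
Total step count: 11. Longest linear sequence: 10 (steps 1, 2 and 4 to 11).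

**Step 9.** This step has four risks:
- closing a ten-membered ring;
- catalyst control of the aldehyde face in an intramolecular reaction;
- turnover of the chromium catalyst at high dilution;
- survival of the sensitive aldehyde.

The fallback sets out from 17 and comes back at 22, and it replaces organochromium chemistry by a closed-shell allylboration. Pd2(dba)3-catalysed borylation of the activated allylic bromide of 17 with B2pin2 (THF, rt, the plain allylic acetate is left alone) gives the ring-locked allylboronate acetal F1. Cold aqueous TFA frees the ring-locked allylboronate aldehyde F2. A chiral phosphoric acid (TRIP, the enantiomer that directs Re-face attack) in toluene at high dilution then triggers the same chair-type C7–C8 closure from a configurationally fixed boronate. The borate translactonises on work-up to 22.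

**Step 7.** The step must form a trisubstituted, electron-poor olefin in an eight-membered ring. The fallback sets out from 12 and comes back at 17; it makes the easier disubstituted olefin by metathesis and adds C13 afterwards. Acryloyl chloride and iPr2NEt convert 12 into the acrylate enal F3. Luche reduction and acetylation as in step 6 give the acrylate acetate F4. Ring-closing metathesis now joins two monosubstituted olefins and gives the cis-enoate lactone F5. Me2AlSPh followed by monomeric formaldehyde (thiolate conjugate addition, then aluminium enolate aldol) gives the sulfide aldol F6 as a diastereomer mixture. NaIO4 oxidation and warming expel the sulfoxide toward C11 and give the hydroxymethyl lactone F7, and CBr4 with PPh3 turns it into 17.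

**Step 1.** This three-component reaction uses a functionalised, thermally limited Grignard reagent, and the excess reagent competes for allyl bromide. The fallback sets out from 5 and comes back at 6, and it separates the two carbon–carbon bond formations. The chelate 5 is quenched with I2 to give the vinyl iodide F8, which is isolated. The allyl group is then attached with retention by Stille coupling with allyltributylstannane (Pd(PPh3)4, CuI, DMF, rt) to give 6.

## Further compounds
F1 | step 9 | ring-locked allylboronate acetal | O=C1OC/C(CC/C=C(/COC(C)=O)CC2OCCO2)=C\C/C=C1/CB3OC(C)(C)C(C)(C)O3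
F2 | step 9 | ring-locked allylboronate aldehyde | O=C1OC/C(CC/C=C(/COC(C)=O)CC=O)=C\C/C=C1/CB3OC(C)(C)C(C)(C)O3
F3 | step 7 | acrylate enal | O=C/C(CC1OCCO1)=C/CC/C(COC(=O)C=C)=C/CC=C
F4 | step 7 | acrylate acetate | CC(=O)OC/C(CC1OCCO1)=C/CC/C(COC(=O)C=C)=C/CC=C
F5 | step 7 | cis-enoate lactone | O=C1OC/C(CC/C=C(/COC(C)=O)CC2OCCO2)=C\C/C=C\1
F6 | step 7 | sulfide aldol | O=C1OC/C(CC/C=C(/COC(C)=O)CC2OCCO2)=C\CC(Sc2ccccc2)C1CO
F7 | step 7 | hydroxymethyl lactone | O=C1OC/C(CC/C=C(/COC(C)=O)CC2OCCO2)=C\C/C=C1/CO
F8 | step 1 | vinyl iodide | OC/C(CCC1OCCCO1)=C\I
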